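## Retrosynthetic overview
1. Glabrol comes from its 7,4'-bis-TBS ether by buffered fluoride cleavage. This keeps the last step cold and near neutral so C2 is not disturbed.
2. The C2–C1' bond and the only stereocentre come from a Rh(I)/(S)-biaryl-diphosphine asymmetric 1,4-addition of a 3-prenyl-4-silyloxyphenylboronic acid to a 7-silyloxy-8-prenylchromone.
3. The 8-prenylchromone comes from an aromatic Claisen rearrangement of the 7-O-(1,1-dimethylallyl) ether, which is made from 7-hydroxychromone by Tsuji–Trost O-alkylation.
4. The boronic acid comes from 4-bromo-2-prenylphenol, made by ortho-C-prenylation of 4-bromophenol.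
5. No ring is built. The benzopyranone and the B-ring benzene are purchased, and ring C is only converted from chromone to chromanone in the key step.

Assumption: the sense of induction in step 8 is assigned by analogy with the addition of arylboronic acids to cyclohexenone catalysed by enantiopure Rh/BINAP, and is taken to be Re-face attack at chromone C2 and hence 2S. It should be confirmed by CD (2S flavanones show a negative band near 290 nm and a positive band near 330 nm). If the sense is reversed, the (R)-ligand is used.

## Route

**Step 1**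
Reactants: 1 2-methylbut-3-en-2-ol; 2 di-tert-butyl dicarbonate
Product: 3 tert-butyl (2-methylbut-3-en-2-yl) carbonate
Conditions: n-BuLi (1.05 equiv), THF, −78 to 0 °C; then 2, 0 °C to rt
Reagents that add atoms: Boc2O (2), CC(C)(C)OC(=O)OC(=O)OC(C)(C)C
Why: This is O-acylation of the lithium tertiary alkoxide, and no other functionality is present.

**Step 2**
Reactants: 4 7-hydroxy-4H-chromen-4-one; 3
Product: 5 7-[(2-methylbut-3-en-2-yl)oxy]-4H-chromen-4-one
Conditions: Pd(PPh3)4 (3 mol %), 3 (1.5 equiv), THF, 0 °C to rt, stopped at full conversion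
Reagents that add atoms: carbonate 3 (delivers C5H9), CC(C)(C)OC(=O)OC(C)(C)C=C
Why: This is a decarboxylative Tsuji–Trost O-allylation in which the phenoxide attacks the more substituted π-allyl terminus under kinetic control; the short time and low temperature prevent re-ionisation to the linear prenyl ether.

**Step 3**
Reactants: 5
Product: 6 7-hydroxy-8-(3-methylbut-2-en-1-yl)-4H-chromen-4-one
Conditions: PhNEt2, 130 °C, 2–3 h, Ar
Reagents that add atoms: none
Why: The aromatic Claisen [3,3] shift transposes the tertiary allyl group into a linear prenyl group, and 7-allyloxybenzopyranones migrate mainly to C8 (higher C7–C8 bond order), with the minor 6-isomer and any 4 from isoprene loss removed by chromatography.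

**Step 4**
Reactants: 6; 7 tert-butyldimethylsilyl chloride
Product: 8 7-(tert-butyldimethylsilyloxy)-8-(3-methylbut-2-en-1-yl)-4H-chromen-4-one
Conditions: TBSCl, imidazole, DMF, rt
Reagents that add atoms: TBSCl (7), CC(C)(C)[Si](C)(C)Cl
Why: Standard phenol silylation removes the acidic OH, which would otherwise protonate aryl-Rh and deactivate the enone.

**Step 5**
Reactants: 9 4-bromophenol; 10 prenyl bromide (1-bromo-3-methylbut-2-ene)
Product: 11 4-bromo-2-(3-methylbut-2-en-1-yl)phenol
Conditions: NaH (1.05 equiv), toluene, 0 °C to rt; then 10 (1.0 equiv), rt, 16 h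
Reagents that add atoms: prenyl bromide (10), CC(C)=CCBr
Why: This is ortho-C-alkylation of a tightly ion-paired sodium phenoxide in a non-polar solvent, by SN2 at the primary carbon; the para position is blocked by Br, the yield is moderate, and the O-prenyl ether is separable.

**Step 6**
Reactants: 11; 7
Product: 12 [4-bromo-2-(3-methylbut-2-en-1-yl)phenoxy](tert-butyl)dimethylsilane
Conditions: TBSCl, imidazole, DMF, rt
Reagents that add atoms: TBSCl (7), CC(C)(C)[Si](C)(C)Cl
Why: Phenol silylation masks the OH for the lithiation and for the Rh step.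

**Step 7**
Reactants: 12; 13 triisopropyl borate
Product: 14 [4-(tert-butyldimethylsilyloxy)-3-(3-methylbut-2-en-1-yl)phenyl]boronic acid
Conditions: n-BuLi (1.1 equiv), THF, −78 °C, 30 min; B(OiPr)3, −78 °C to rt; aq NH4Cl (pH about 5)
Reagents that add atoms: B(OiPr)3 (13), CC(C)OB(OC(C)C)OC(C)C; water, O
Why: Br/Li exchange at −78 °C is faster than allylic or benzylic deprotonation, the aryllithium is para to the OTBS group so no silyl migration is possible, and borate trapping with hydrolysis gives the acid.

**Step 8**
Reactants: 8; 14 (1.8–2.0 equiv)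
Product: 15 (2S)-7-(tert-butyldimethylsilyloxy)-2-[4-(tert-butyldimethylsilyloxy)-3-(3-methylbut-2-en-1-yl)phenyl]-8-(3-methylbut-2-en-1-yl)-2,3-dihydro-4H-chromen-4-one
Conditions: [RhCl(C2H4)2]2 (1.5 mol %), (S)-MeO-F12-BIPHEP (3.3 mol %), aq KOH (10 mol %), toluene/H2O 10:1, 25–35 °C
Reagents that add atoms: boronic acid 14 (delivers the aryl group), CC(C)=CCc1cc(B(O)O)ccc1O[Si](C)(C)C(C)(C)C; water supplies only H
Why: In this Hayashi–Miyaura asymmetric 1,4-addition the electron-poor (S)-diphosphine–Rh–aryl species inserts into the Re face of C2 and sets 2S (expected ≥95% ee); trisubstituted prenyl alkenes do not insert, and the borate-buffered toluene medium at room temperature avoids retro-oxa-Michael opening and TBS loss.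

**Step 9**
Reactants: 15
Product: 16 (2S)-glabrol
Conditions: TBAF (2.4 equiv)/AcOH (3.0 equiv) premixed, THF, 0 °C, 20–30 min; pH 6–7 phosphate work-up
Reagents that add atoms: none
Why: Fluoride cleaves the aryl silyl ethers while AcOH protonates the phenoxides at once, so the base-induced ring-opening that racemises C2 is avoided, and no strong acid is present to cyclise the ortho-prenylphenols to chromans.

## Compound list
1 | 2-methylbut-3-en-2-ol | CC(C)(O)C=C | starting material
2 | di-tert-butyl dicarbonate | CC(C)(C)OC(=O)OC(=O)OC(C)(C)C | starting material (reagent)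
3 | tert-butyl (2-methylbut-3-en-2-yl) carbonate | CC(C)(C)OC(=O)OC(C)(C)C=C | intermediate
4 | 7-hydroxy-4H-chromen-4-one | O=c1ccoc2cc(O)ccc12 | starting material
5 | 7-[(2-methylbut-3-en-2-yl)oxy]-4H-chromen-4-one | C=CC(C)(C)Oc1ccc2c(=O)ccoc2c1 | intermediate
6 | 7-hydroxy-8-prenyl-4H-chromen-4-one | CC(C)=CCc1c(O)ccc2c(=O)ccoc12 | intermediate
7 | tert-butyldimethylsilyl chloride | CC(C)(C)[Si](C)(C)Cl | starting material (reagent)
8 | 7-(TBS-oxy)-8-prenyl-4H-chromen-4-one | CC(C)=CCc1c(O[Si](C)(C)C(C)(C)C)ccc2c(=O)ccoc12 | intermediate
9 | 4-bromophenol | Oc1ccc(Br)cc1 | starting material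
10 | prenyl bromide | CC(C)=CCBr | starting material
11 | 4-bromo-2-prenylphenol | CC(C)=CCc1cc(Br)ccc1O | intermediate
12 | 4-bromo-2-prenylphenyl TBS ether | CC(C)=CCc1cc(Br)ccc1O[Si](C)(C)C(C)(C)C | intermediate
13 | triisopropyl borate | CC(C)OB(OC(C)C)OC(C)C | starting material (reagent)
14 | [4-(TBS-oxy)-3-prenylphenyl]boronic acid | CC(C)=CCc1cc(B(O)O)ccc1O[Si](C)(C)C(C)(C)C | intermediate
15 | (2S)-7,4'-bis-O-TBS-glabrol | CC(C)=CCc1cc([C@@H]2CC(=O)c3ccc(O[Si](C)(C)C(C)(C)C)c(CC=C(C)C)c3O2)ccc1O[Si](C)(C)C(C)(C)C | intermediate
16 | (2S)-glabrol | CC(C)=CCc1cc([C@@H]2CC(=O)c3ccc(O)c(CC=C(C)C)c3O2)ccc1O | target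

## Summary
Total steps: 9.
Longest linear sequence: 6 steps (1, 2, 3, 4, 8, 9). This is 5 steps from 7-hydroxychromone and 5 from 4-bromophenol.

Steps most likely to fail:
1. **Step 8.** The chromone is electron-rich, the boronic acid is prone to protodeboronation, and conversion or ee may be low. Fallback: set C2 by C–O bond formation instead.
   - Condense the allyl β-keto ester of 4-O-TBS-3-prenylresacetophenone with 4-TBSO-3-prenylbenzaldehyde in a Knoevenagel reaction.
   - Cyclise with a cinchona-thiourea catalyst in an asymmetric intramolecular oxa-Michael reaction.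
   - Remove the ester by neutral Pd(0) deallylative decarboxylation.
2. **Step 3, together with its precursor step 2.** The risks are the C8/C6 ratio, isoprene loss, and the linear ether formed in step 2 giving a reverse-prenyl product. Fallback: drop the pericyclic approach. Iodinate 4 at C8 (NIS), silylate, and install the prenyl group by Pd-catalysed cross-coupling with prenyl-Bpin or prenyl-SnBu3 to reach 8.
3. **Step 9.** The ee may erode through transient phenoxide and ring-opening. Fallback: change the protecting-group class to MOM ethers (MOMCl/DIPEA in steps 4 and 6). These are cleaved on the Lewis-acid side (ZnBr2/n-PrSH, CH2Cl2, 0 °C), where no phenoxide forms. Any shortfall in ee is then corrected by chiral HPLC or recrystallisation.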